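(The data stem from a simulated flask for an exercise; noise was put on by code.)

Molar minutes are the unit we would answer you in: reagent concentration multiplied by time, counted against powers of ten of free substrate. With reagent taken as steady over a stretch, the fall of substrate is pseudo-first-order, so its logarithm should drop in step with molar minutes. Taking reagent as its charge less the target made, averaged over the stretch, the east run gives 2.70 M·min per decade and the west run 2.13 M·min, both at −25 °C. Their mean, 2.42 M·min, is our decade dose, the molar minutes that take free substrate down by one power of ten.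

| setting | west | south-east | east | Tuesday's | Thursday's | Saturday's | Sunday's |
|---|---|---|---|---|---|---|---|
| substrate | 0.26 M | 0.88 M | 0.20 M | 0.20 M | 0.20 M | 0.60 M | 0.60 M |
| reagent | 1.8 equiv | 1.8 equiv | 1.6 equiv | 1.80 equiv | 0.900 equiv | 0.900 equiv | 1.80 equiv |
| temperature | −25 °C | −14 °C | −25 °C | −20 °C | −20 °C | −20 °C | −20 °C |
| remark | run made earlier | run made earlier | run made earlier |  |  |  |  |
| time |  |  |  | 20 min | 20 min | 20 min | 20 min |

| run | time / min | target / % | substrate / % |
|---|---|---|---|
| west | 2.50 | 48.2 | 9.5 |
| west | 5.00 | 65.5 | 4.0 |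
| west | 8.00 | 74.1 | 2.2 |
| west | 10.0 | 75.0 | 1.7 |
| south-east | 2.50 | 60.6 | 0.3 |
| south-east | 5.00 | 63.5 | 0 |
| south-east | 8.00 | 63.1 | 0 |
| south-east | 10.0 | 63.5 | 0 |
| east | 0.833 | 14.6 | 17.9 |
| east | 2.00 | 32.4 | 14.4 |
| east | 4.00 | 49.8 | 7.6 |
| east | 10.0 | 67.1 | 3.2 |

(readings scatter by 1 percentage point)

1. all flasks from highest to lowest amount of target, in percent of the substrate charged, at 20 min (Tuesday's / Thursday's / Saturday's / Sunday's)
2. the same order at 4.0 min (Tuesday's / Thursday's / Saturday's / Sunday's)
3. the amount of target, in percent of the substrate charged of the flask you put first, at 20 min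
4. the amount of target, in percent of the substrate charged of the flask you put last, at 20 min



Thursday's has about as much reagent as substrate, so we take half its charge as the mean, 0.0900 M. Over 20 min that buys 0.745 decades. With the west run's 75.0% as ceiling, this gives about 61.5%, and we put Thursday's last. Saturday's buys 2.24 decades on the same reckoning, so we expect it ahead of Thursday's. We put Tuesday's first, near 75.0%, then Sunday's, then Saturday's. At 4.0 min, charge times time gives Sunday's 1.79 decades and Thursday's 0.298, so those two stand first and last, and we cannot part Tuesday's from Saturday's between them.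

Your forecast has Tuesday's > Thursday's > Sunday's > Saturday's at 20 min, with 77% and 62%, and Tuesday's > Sunday's > Saturday's > Thursday's at 4.0 min; it calls Thursday's “cleaner but slow late on”. We part on Thursday's, which it holds at 69. Our 61.5% is for Thursday's, its 62% for Saturday's.

The flasks give Tuesday's > Sunday's > Saturday's > Thursday's at 20 min, with 75.6% and 54.6%, and Sunday's > Tuesday's > Saturday's > Thursday's at 4.0 min.

    substrate + reagent → isomer of the product (k = 0.0150 /M/s, Ea = 47.0 kJ/mol)
    reagent + tautomer → target (k = 0.0270 /M/s, Ea = 37.0 kJ/mol)
    substrate ⇌ tautomer (K = 2.40, k = 0.160 /s, Ea = 56.0 kJ/mol, ΔH = −41.0 kJ/mol)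
    2 substrate → homo dimer (k = 0.00430 /M/s, Ea = 62.0 kJ/mol)
    reagent ⇌ dormant form (K = 1.70, k = 9.50 × 10⁻⁴ /s, Ea = 85.0 kJ/mol, ΔH = −6.00 kJ/mol)
    (constants at −20 °C)

In Tuesday's at 20.0 min, tautomer has a half-life of 5.9 min by its step to target, with 0.0719 M of reagent left, which is a decade dose of 1.42 M·min, smaller than our 2.42 M·min. In the neighbouring flask like Tuesday's but with 0.450 equiv, 3.02% of the reagent's own charge is left at 20.0 min, which at that moment gives the step to target a pace in decades of 0.00191 /min, slower than the 0.0507 /min of Tuesday's, and tautomer stands at 38.3%.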